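**Plan**

- Retrosynthesis: the ring B silyl ether is cut last. The central cut opens ring A across A C1–A C2 and A C5–A C6, giving a 2-chloro-1,3-dimethoxy-1-silyloxybutadiene and the but-2-ynoate ester of an O-2-protected methyl orsellinate. The aryl ester O–acyl bond then leads back to methyl orsellinate and but-2-ynoic acid, and the diene to methyl 2-chloroacetoacetate.
- Enabling feature: ring A carries the depside carbonyl on C1, OH on C2, Cl on C3, OMe on C4, H on C5 and CH3 on C6. C2–C3–C4–C5 is a 1,3-dioxygenated diene with the chlorine already between the two oxygens, and the C1–C6 edge (carbonyl-bearing carbon next to methyl-bearing carbon) is a but-2-ynoate.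
- Forward order: the diene is made in two steps. Ring B is bought as methyl orsellinate, acylated at O-4 and silylated at O-2. Ring A, the only ring built, is formed last on the finished ester linkage by cycloaddition and loss of methanol, and desilylation ends the route.
- Stereochemistry: the target has no stereocentre. The alkene geometries of the diene precursors and the ketal carbon of the cycloadduct disappear on aromatisation.

Key step: step 5

Remark: the enol ether of step 1 is drawn as the Z isomer (methoxy trans to the ester) and the ketene acetal geometry of the diene is left open; neither survives into the aromatic ring.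

**Step 1**
Reactants: 1 methyl 2-chloroacetoacetate (methyl 2-chloro-3-oxobutanoate)
Product: 3 methyl (Z)-2-chloro-3-methoxybut-2-enoate, via dimethyl ketal 2 (not isolated)
Conditions: HC(OMe)3 (neat, 1.5 equiv), cat. H2SO4, rt; then cat. TsOH, distil (bath ca. 130 °C, reduced pressure)
Reagents that add atoms: trimethyl orthoformate, COC(OC)OC
Why: Acid-catalysed ketalisation of the ketone by the orthoester and loss of methanol on distillation (enol ether formation from a β-keto ester) should give the ester-conjugated, tetrasubstituted enol ether, which is the thermodynamic product.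

**Step 2**
Reactants: 3 methyl (Z)-2-chloro-3-methoxybut-2-enoate
Product: 5 2-chloro-1,3-dimethoxy-1-(trimethylsilyloxy)buta-1,3-diene, via lithium dienolate 4 (not isolated)
Conditions: LiN(iPr)2 (commercial solution, 1.1 equiv), THF, −78 °C; TMSCl, −78 to 0 °C; pentane, filtration under argon, concentration, bulb-to-bulb distillation
Reagents that add atoms: chlorotrimethylsilane, C[Si](C)(C)Cl
Why: γ-Deprotonation of a 3-alkoxy-2-enoate and O-silylation of the extended enolate (vinylketene silyl acetal formation) should work because 3 has no α-hydrogen, the amide base does not attack the ester or the vinylic C–Cl bond at −78 °C, and the hard silyl chloride traps the dienolate on oxygen.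

**Step 3**
Reactants: 6 methyl orsellinate (methyl 2,4-dihydroxy-6-methylbenzoate); 7 but-2-ynoic acid
Product: 9 methyl 4-(but-2-ynoyloxy)-2-hydroxy-6-methylbenzoate, via O-acylisourea 8 (not isolated)
Conditions: DCC (1.05 equiv), DMAP (5 mol %), CH2Cl2, −20 to 0 °C
Reagents that add atoms: none
Why: Steglich esterification; the 4-OH is the only phenol not locked in a hydrogen bond to the neighbouring ester carbonyl, so one equivalent of carbodiimide-activated acid should acylate it selectively, and the low temperature and small DMAP loading should keep the catalyst from adding to the ynoate.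

**Step 4**
Reactants: 9 methyl 4-(but-2-ynoyloxy)-2-hydroxy-6-methylbenzoate
Product: 10 methyl 4-(but-2-ynoyloxy)-2-[(tert-butyldimethylsilyl)oxy]-6-methylbenzoate
Conditions: TBSOTf (1.3 equiv), 2,6-lutidine (2 equiv), CH2Cl2, 0 °C
Reagents that add atoms: tert-butyldimethylsilyl trifluoromethanesulfonate, CC(C)(C)[Si](C)(C)OS(=O)(=O)C(F)(F)F
Why: Silylation of a phenol with a silyl triflate and a hindered pyridine should overcome the hydrogen bond of the salicylate OH without a nucleophile or strong base that could add to the ynoate or cleave the aryl ester, and it removes the proton that would otherwise quench the silyl ketene acetal in step 5.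

**Step 5**
Reactants: 10 methyl 4-(but-2-ynoyloxy)-2-[(tert-butyldimethylsilyl)oxy]-6-methylbenzoate; 5 2-chloro-1,3-dimethoxy-1-(trimethylsilyloxy)buta-1,3-diene (3 equiv)
Product: 13 methyl 2-[(tert-butyldimethylsilyl)oxy]-4-[(3-chloro-2-hydroxy-4-methoxy-6-methylbenzoyl)oxy]-6-methylbenzoate, via cycloadduct 11 (not isolated), via aryl trimethylsilyl ether 12 (not isolated)
Conditions: toluene (1 M), sealed tube, argon, 90 to 110 °C; then THF, 0.1 M aq. HCl, 0 °C
Reagents that add atoms: none
Why: A [4+2] cycloaddition (probably asynchronous, with the Michael-type bond leading) of the electron-rich vinylketene acetal to the electron-poor ynoate should give cyclohexa-1,4-diene 11, which aromatises by 1,4-loss of methanol from the ketal carbon and the ring CH2 to aryl silyl ether 12, and dilute acid then frees the chelated phenol while the bulkier ring B silyl ether stays. The closest known reaction type is the Diels–Alder reaction of 1-alkoxy-1-silyloxy-3-alkoxybutadienes with acetylenic esters, which gives resorcylates after loss of alcohol. Ring A is closed in an intermolecular [4+2] mode, with A C5–A C6 and A C1–A C2 both formed in this step. No stereocentre is created, and the racemic ketal carbon of 11 is destroyed on aromatisation. The step needs regioselectivity: the diene CH2 terminus, made the most nucleophilic carbon by the three donor oxygens, must bond to the β (methyl-bearing) alkyne carbon, the most electrophilic carbon of the ynoate, so that the ester ends up between OH and CH3 and the chlorine carried on the diene sits between the two oxygens. It also needs enough dienophile reactivity and no proton source, which the electron-poor aryl ester and the silylated ring B phenol should provide.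

**Step 6**
Reactants: 13 methyl 2-[(tert-butyldimethylsilyl)oxy]-4-[(3-chloro-2-hydroxy-4-methoxy-6-methylbenzoyl)oxy]-6-methylbenzoate
Product: 14 methyl 4-[(3-chloro-2-hydroxy-4-methoxy-6-methylbenzoyl)oxy]-2-hydroxy-6-methylbenzoate (target)
Conditions: HF·pyridine, THF/pyridine, 0 °C to rt
Reagents that add atoms: none
Why: Fluoride-induced cleavage of an aryl silyl ether (desilylation driven by Si–F bond formation) under buffered, weakly acidic conditions should leave the hindered depside ester, the methyl ester, the aryl methyl ether and the aryl chloride untouched.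

**Compound list**

1 | methyl 2-chloroacetoacetate (racemic, configurationally labile) | CC(=O)C(Cl)C(=O)OC | starting material
2 | methyl 2-chloro-3,3-dimethoxybutanoate (racemic, not isolated) | COC(C)(OC)C(Cl)C(=O)OC | intermediate
3 | methyl (Z)-2-chloro-3-methoxybut-2-enoate | CO/C(C)=C(\Cl)C(=O)OC | intermediate
4 | lithium 2-chloro-1,3-dimethoxybuta-1,3-dien-1-olate (not isolated) | COC(=C)C(Cl)=C(OC)[O-].[Li+] | intermediate
5 | 2-chloro-1,3-dimethoxy-1-(trimethylsilyloxy)buta-1,3-diene (ketene acetal geometry open) | COC(=C)C(Cl)=C(OC)O[Si](C)(C)C | intermediate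
6 | methyl orsellinate (methyl 2,4-dihydroxy-6-methylbenzoate) | COC(=O)c1c(C)cc(O)cc1O | starting material
7 | but-2-ynoic acid | CC#CC(=O)O | starting material
8 | O-(but-2-ynoyl)-N,N'-dicyclohexylisourea (not isolated) | CC#CC(=O)OC(=NC1CCCCC1)NC1CCCCC1 | intermediate
9 | methyl 4-(but-2-ynoyloxy)-2-hydroxy-6-methylbenzoate | CC#CC(=O)Oc1cc(C)c(C(=O)OC)c(O)c1 | intermediate
10 | methyl 4-(but-2-ynoyloxy)-2-[(tert-butyldimethylsilyl)oxy]-6-methylbenzoate | CC#CC(=O)Oc1cc(C)c(C(=O)OC)c(O[Si](C)(C)C(C)(C)C)c1 | intermediate
11 | 3-[(tert-butyldimethylsilyl)oxy]-4-(methoxycarbonyl)-5-methylphenyl 5-chloro-4,6-dimethoxy-2-methyl-6-(trimethylsilyloxy)cyclohexa-1,4-diene-1-carboxylate (racemic, not isolated) | COC1(O[Si](C)(C)C)C(Cl)=C(OC)CC(C)=C1C(=O)Oc1cc(C)c(C(=O)OC)c(O[Si](C)(C)C(C)(C)C)c1 | intermediate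
12 | methyl 2-[(tert-butyldimethylsilyl)oxy]-4-{[3-chloro-4-methoxy-6-methyl-2-(trimethylsilyloxy)benzoyl]oxy}-6-methylbenzoate (not isolated) | COC(=O)c1c(C)cc(OC(=O)c2c(C)cc(OC)c(Cl)c2O[Si](C)(C)C)cc1O[Si](C)(C)C(C)(C)C | intermediate
13 | methyl 2-[(tert-butyldimethylsilyl)oxy]-4-[(3-chloro-2-hydroxy-4-methoxy-6-methylbenzoyl)oxy]-6-methylbenzoate | COC(=O)c1c(C)cc(OC(=O)c2c(C)cc(OC)c(Cl)c2O)cc1O[Si](C)(C)C(C)(C)C | intermediate
14 | methyl 4-[(3-chloro-2-hydroxy-4-methoxy-6-methylbenzoyl)oxy]-2-hydroxy-6-methylbenzoate | COC(=O)c1c(C)cc(OC(=O)c2c(C)cc(OC)c(Cl)c2O)cc1O | target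

**Totals**

Total step count: 6. Longest linear sequence: 4 steps (6 → 9 → 10 → 13 → 14; the diene branch 1 → 3 → 5 → 13 → 14 is equally long).

**Steps most likely to fail**

1. Step 5. The cycloaddition to the β-methyl ynoate may be slower than thermal decay of the diene (silyl migration, oligomerisation). Part of the adduct may also aromatise by loss of silanol in place of methanol, which would leave a 2-methoxy group on ring A. The fallback sets out from diene 5 and comes back at target 14; it keeps the cycloaddition but forms the depside bond afterwards. Diene 5 should react near room temperature with commercial benzyl buta-2,3-dienoate, a far more reactive allenic dienophile. The CH2 terminus attacks the central allene carbon, and loss of methanol with inward shift of the exocyclic methylene gives, after dilute acid, benzyl 3-chloro-2-hydroxy-4-methoxy-6-methylbenzoate F1. Hydrogenolysis (H2, Pd/C, EtOAc, stopped after one equivalent of uptake to spare the aryl chloride) should give 3-chloro-2-hydroxy-4-methoxy-6-methylbenzoic acid F2. Condensation of F2 with methyl orsellinate 6 by trifluoroacetic anhydride in toluene, the classical depside esterification in which only the non-chelated 4-OH reacts, should give 14 directly.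

2. Step 2. γ-Deprotonation of the chloro enol ether may be incomplete, the dienolate may be silylated on carbon, or the diene may hydrolyse during isolation. The fallback sets out from 1 and comes back at 13. Et3N and TMSCl should convert 1 into methyl 2-chloro-3-(trimethylsilyloxy)but-2-enoate F3. LiN(iPr)2 and TMSCl in THF at −78 °C should then give 2-chloro-1-methoxy-1,3-bis(trimethylsilyloxy)buta-1,3-diene F4, an established sequence for bis-silyl dienes of 2-chloroacetoacetates. Cycloaddition of F4 with 10 under the conditions of step 5 and dilute acid work-up should give methyl 2-[(tert-butyldimethylsilyl)oxy]-4-[(3-chloro-2,4-dihydroxy-6-methylbenzoyl)oxy]-6-methylbenzoate F5. Its non-chelated, chlorine-flanked 4-OH on ring A should be methylated selectively by one equivalent of Me3SiCHN2 in MeOH/toluene at 0 °C to give 13.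

3. Step 3. With only one equivalent of activated acid the acylation may stall, or it may spill over to the chelated 2-OH, and the nucleophilic catalyst may add to the ynoate. The fallback sets out from 6 and comes back at 10; it masks O-2 before O-4 is acylated, so that the acid can be used in excess. Benzylation (BnBr, K2CO3, acetone), selective for the 4-OH, should give methyl 4-(benzyloxy)-2-hydroxy-6-methylbenzoate F6. TBSOTf and 2,6-lutidine should give methyl 4-(benzyloxy)-2-[(tert-butyldimethylsilyl)oxy]-6-methylbenzoate F7. Hydrogenolysis (H2, Pd/C, EtOAc) should give methyl 2-[(tert-butyldimethylsilyl)oxy]-4-hydroxy-6-methylbenzoate F8. Its single free phenol is then esterified with excess 7 and DCC at −20 °C to give 10.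

**Further compounds**

F1 | step 5 | benzyl 3-chloro-2-hydroxy-4-methoxy-6-methylbenzoate | Cc1cc(OC)c(Cl)c(O)c1C(=O)OCc1ccccc1
F2 | step 5 | 3-chloro-2-hydroxy-4-methoxy-6-methylbenzoic acid | Cc1cc(OC)c(Cl)c(O)c1C(=O)O
F3 | step 2 | methyl 2-chloro-3-(trimethylsilyloxy)but-2-enoate | CC(O[Si](C)(C)C)=C(Cl)C(=O)OC
F4 | step 2 | 2-chloro-1-methoxy-1,3-bis(trimethylsilyloxy)buta-1,3-diene | C=C(O[Si](C)(C)C)C(Cl)=C(OC)O[Si](C)(C)C
F5 | step 2 | methyl 2-[(tert-butyldimethylsilyl)oxy]-4-[(3-chloro-2,4-dihydroxy-6-methylbenzoyl)oxy]-6-methylbenzoate | COC(=O)c1c(C)cc(OC(=O)c2c(C)cc(O)c(Cl)c2O)cc1O[Si](C)(C)C(C)(C)C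
F6 | step 3 | methyl 4-(benzyloxy)-2-hydroxy-6-methylbenzoate | COC(=O)c1c(C)cc(OCc2ccccc2)cc1O
F7 | step 3 | methyl 4-(benzyloxy)-2-[(tert-butyldimethylsilyl)oxy]-6-methylbenzoate | COC(=O)c1c(C)cc(OCc2ccccc2)cc1O[Si](C)(C)C(C)(C)C
F8 | step 3 | methyl 2-[(tert-butyldimethylsilyl)oxy]-4-hydroxy-6-methylbenzoate | COC(=O)c1c(C)cc(O)cc1O[Si](C)(C)C(C)(C)C
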